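**Plan**

1. Retrosynthesis: the isopropenyl group (from a C3 ester via a tertiary alcohol), the C9 acetate and the C1 isobutyrate lead back to spiro keto ester 9. In 9 the two ring A bonds C1–C2 and C4–C5 are cut together, giving the O-allyl enol ether 7 of formyl enone 5. Ring B of 5 is cut at C9–C10 and C5–C6 into silyloxy diene 2 and crotonaldehyde 3.
2. Enabling feature: the oxygen-bearing C1 of ring A is bonded to the spiro carbon C5, and C5 is the γ-carbon of the ring B enone (O=C8–C7=C6–C5). With C1 as an aldehyde, ring B is a doubly vinylogous acid whose enol oxygen can carry C2–C3–C4 as an allyl group, so a Claisen shift makes C4–C5 and frees a pent-4-enal that closes C1–C2 by hydroacylation.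
3. Forward order: ring B first (organocatalytic Mukaiyama–Michael addition and ring closure), then ring A in one operation, then redox and ester adjustments. The helpers (C3 ester, C1 ketone, a temporary C8 alcohol) are converted or removed in steps 5–10.
4. Stereochemistry: C10 from iminium catalysis; C5 from the Claisen shift anti to the C10 methyl; C3 from the chiral rhodium catalyst; C1 from the CBS reduction; C9 from acetoxylation trans to the C10 methyl.
5. Locants of the target are used for all spiro compounds: C1 (O-bearing), C3 (side chain), C5 (spiro), C6 (vinylic methyl), C8 (ketone), C9, C10 (methyl).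

Key step: step 4

Assumption: the sense of induction of the two chiral catalysts is taken from the usual models (the (2S,5S)-imidazolidinone directs attack to the Re face of C3 of crotonaldehyde, so its mirror image is used; (S)-BINAP is assumed to give 3S). If a test run shows the opposite sense, the mirror-image catalyst is used.

**Step 1**
Reactants: 1 (3E)-4-methoxypent-3-en-2-one
Product: 2 tert-butyl{[(3E)-4-methoxypenta-1,3-dien-2-yl]oxy}dimethylsilane
Conditions: TBSOTf, Et3N, Et2O, 0 °C
Reagents that add atoms: tert-butyldimethylsilyl trifluoromethanesulfonate, CC(C)(C)[Si](C)(C)OS(=O)(=O)C(F)(F)F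
Why: Soft enolisation of the vinylogous ester at the acetyl methyl group and O-silylation (silyl enol ether formation) should give the cross-conjugated 2-silyloxy diene with the enol ether geometry unchanged.

**Step 2**
Reactants: 2 tert-butyl{[(3E)-4-methoxypenta-1,3-dien-2-yl]oxy}dimethylsilane; 3 (2E)-but-2-enal
Product: 5 (6R)-2,6-dimethyl-4-oxocyclohex-2-ene-1-carbaldehyde, via keto aldehyde 4 (not isolated)
Conditions: (2R,5R)-5-benzyl-2-tert-butyl-3-methylimidazolidin-4-one·CF3CO2H (20 mol %), CH2Cl2, H2O (2 equiv), −50 °C; then pyrrolidine (20 mol %), AcOH, 23 °C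
Reagents that add atoms: water, O
Why: Iminium activation of crotonaldehyde should direct the terminal CH2 of the silyloxy diene to the Si face of C3 (organocatalytic Mukaiyama–Michael addition), which sets the future C10 methyl centre, and the freed aldehyde then closes ring B by 6-endo enamine addition–elimination at the β-methoxy enone with loss of methanol; 5 is obtained as C1 epimers and enol tautomer, which does not matter.

**Step 3**
Reactants: 5 (6R)-2,6-dimethyl-4-oxocyclohex-2-ene-1-carbaldehyde; 6 ethyl 2-(hydroxymethyl)prop-2-enoate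
Product: 7 ethyl 2-[({[(6R)-2,6-dimethyl-4-oxocyclohex-2-en-1-ylidene]methyl}oxy)methyl]prop-2-enoate (E/Z mixture at the exocyclic double bond)
Conditions: PPh3, DIAD, THF, 0 to 23 °C
Reagents that add atoms: none
Why: Mitsunobu alkylation of the acidic doubly vinylogous acid should occur at the unhindered formyl-derived enol oxygen (hard alkoxyphosphonium electrophile), and any material alkylated at C1 is compound 8 itself and converges in step 4.

**Step 4**
Reactants: 7 ethyl 2-[({[(6R)-2,6-dimethyl-4-oxocyclohex-2-en-1-ylidene]methyl}oxy)methyl]prop-2-enoate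
Product: 9 ethyl (3S,5R,10R)-6,10-dimethyl-1,8-dioxospiro[4.5]dec-6-ene-3-carboxylate, via formyl acrylate 8 (not isolated)
Conditions: PhCl, BHT (cat.), 150 °C, sealed tube; cool to 25 °C; then [Rh((S)-BINAP)]BF4 (5 mol %, from [Rh(nbd)((S)-BINAP)]BF4 and H2), CH2Cl2, 25 °C
Reagents that add atoms: none
Why: Heating effects the [3,3] sigmatropic (Claisen) shift of the allyl enol ether through a chair transition state, which forms C4–C5 on the face of the exocyclic enol double bond opposite the C10 methyl group (allylic 1,3-strain holds that methyl pseudoaxial) and so sets the spiro centre as 5R while unmasking the C1 aldehyde 8. The cationic monovalent-rhodium catalyst then inserts into the aldehyde C–H bond, the hydride migrates to C3 of the 1,1-disubstituted acrylate, and the six-membered acyl–alkyl rhodacycle undergoes C1–C2 reductive elimination, which closes the five-membered ring A (closure by reductive elimination from a rhodacycle, not a direct 5-endo attack). The closest known reaction types are the tandem Claisen rearrangement/intramolecular hydroacylation of allyl vinyl ethers to spirocyclic cyclopentanones and the enantioselective hydroacylation of 4-substituted pent-4-enals with cationic rhodium–BINAP catalysts, a class in which 4-alkoxycarbonyl substrates perform well. C3 is set by the catalyst: the BINAP ligand selects the alkene face that receives the hydride and should give 3S, the substrate's own bias at this remote carbon being small. The step needs hydroacylation to outrun decarbonylation, which the quaternary α-carbon, the chelating diphosphine and the low temperature favour, and it needs the ring B enone to stay untouched, which it should because it offers no aldehyde C–H bond and no chelating alkene.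

**Step 5**
Reactants: 9 ethyl (3S,5R,10R)-6,10-dimethyl-1,8-dioxospiro[4.5]dec-6-ene-3-carboxylate
Product: 10 ethyl (1R,3S,5R,10R)-1,8-dihydroxy-6,10-dimethylspiro[4.5]dec-6-ene-3-carboxylate (C8 epimers)
Conditions: (S)-2-methyl-CBS-oxazaborolidine (0.3 equiv), BH3·SMe2 (3 equiv), THF, −20 °C; MeOH quench
Reagents that add atoms: none
Why: The CBS reduction differentiates the quaternary C5 from the C2 methylene and should deliver hydride to the C1 ketone from the face anti to the C10 methyl (matched with the substrate bias) to give 1R; the enone carbonyl is reduced as well, which protects it for step 6, and the ester is untouched.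

**Step 6**
Reactants: 10 ethyl (1R,3S,5R,10R)-1,8-dihydroxy-6,10-dimethylspiro[4.5]dec-6-ene-3-carboxylate
Product: 11 (1R,3S,5R,10R)-3-(2-hydroxypropan-2-yl)-6,10-dimethylspiro[4.5]dec-6-ene-1,8-diol (C8 epimers)
Conditions: MeMgBr (6 equiv), THF, −20 to 0 °C; aq NH4Cl
Reagents that add atoms: methylmagnesium bromide, C[Mg]Br
Why: Double Grignard addition to the ester, the only carbonyl group left, should give the tertiary alcohol that masks the isopropenyl group; the trans 1,3-relationship of C1–OH and the ester prevents lactonisation.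

**Step 7**
Reactants: 11 (1R,3S,5R,10R)-3-(2-hydroxypropan-2-yl)-6,10-dimethylspiro[4.5]dec-6-ene-1,8-diol
Product: 12 (1R,3S,5R,10R)-1-hydroxy-3-(2-hydroxypropan-2-yl)-6,10-dimethylspiro[4.5]dec-6-en-8-one
Conditions: MnO2 (activated, excess), CH2Cl2, 23 °C
Reagents that add atoms: none
Why: Activated MnO2 oxidises only the allylic C8 alcohol (allylic alcohol oxidation) and should leave the saturated secondary and the tertiary alcohol alone, restoring the enone.

**Step 8**
Reactants: 12 (1R,3S,5R,10R)-1-hydroxy-3-(2-hydroxypropan-2-yl)-6,10-dimethylspiro[4.5]dec-6-en-8-one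
Product: 13 (1R,3S,5R,10R)-3-(2-hydroxypropan-2-yl)-6,10-dimethyl-8-oxospiro[4.5]dec-6-en-1-yl 2-methylpropanoate
Conditions: (i-PrCO)2O, Et3N, DMAP (cat.), CH2Cl2, 23 °C
Reagents that add atoms: 2-methylpropanoic anhydride, CC(C)C(=O)OC(=O)C(C)C
Why: DMAP-catalysed acylation should esterify the secondary C1 alcohol while the tertiary alcohol stays free under these conditions.

**Step 9**
Reactants: 13 (1R,3S,5R,10R)-3-(2-hydroxypropan-2-yl)-6,10-dimethyl-8-oxospiro[4.5]dec-6-en-1-yl 2-methylpropanoate
Product: 14 (1R,3S,5R,9R,10S)-9-(acetyloxy)-3-(2-hydroxypropan-2-yl)-6,10-dimethyl-8-oxospiro[4.5]dec-6-en-1-yl 2-methylpropanoate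
Conditions: Mn(OAc)3·2H2O (4 equiv), PhH, reflux, azeotropic removal of water
Reagents that add atoms: manganese triacetate, CC(=O)[O-].CC(=O)[O-].CC(=O)[O-].[Mn+3]
Why: α′-Acetoxylation of the enone through its trivalent-manganese enolate should place the acetate on C9 anti to the neighbouring C10 methyl, and the epimerisable α-acetoxy ketone can settle in the trans arrangement; no isolated alkene is present at this stage.

**Step 10**
Reactants: 14 (1R,3S,5R,9R,10S)-9-(acetyloxy)-3-(2-hydroxypropan-2-yl)-6,10-dimethyl-8-oxospiro[4.5]dec-6-en-1-yl 2-methylpropanoate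
Product: 15 (1R,3S,5R,9R,10S)-9-(acetyloxy)-6,10-dimethyl-8-oxo-3-(prop-1-en-2-yl)spiro[4.5]dec-6-en-1-yl 2-methylpropanoate (target)
Conditions: Burgess reagent (methyl N-(triethylammoniosulfonyl)carbamate), PhMe, 60 °C
Reagents that add atoms: none
Why: Burgess dehydration proceeds by syn-elimination of the sulfamate ester, which on statistical and steric grounds should favour loss of a methyl hydrogen over the ring C3–H and gives the isopropenyl group without touching the esters or the α-acetoxy ketone.

**Compound list**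

1 | (3E)-4-methoxypent-3-en-2-one | CO/C(C)=C/C(C)=O | starting material
2 | tert-butyl{[(3E)-4-methoxypenta-1,3-dien-2-yl]oxy}dimethylsilane | CO/C(C)=C/C(=C)O[Si](C)(C)C(C)(C)C | intermediate
3 | (2E)-but-2-enal | C/C=C/C=O | starting material
4 | (3S,6E)-7-methoxy-3-methyl-5-oxooct-6-enal | O=CC[C@H](C)CC(=O)/C=C(\C)OC | intermediate
5 | (6R)-2,6-dimethyl-4-oxocyclohex-2-ene-1-carbaldehyde (C1 epimers, enol tautomer) | O=CC1C(C)=CC(=O)C[C@H]1C | intermediate
6 | ethyl 2-(hydroxymethyl)prop-2-enoate | C=C(CO)C(=O)OCC | starting material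
7 | ethyl 2-[({[(6R)-2,6-dimethyl-4-oxocyclohex-2-en-1-ylidene]methyl}oxy)methyl]prop-2-enoate (E/Z mixture) | CCOC(=O)C(=C)COC=C1C(C)=CC(=O)C[C@H]1C | intermediate
8 | ethyl 2-{[(1R,6R)-1-formyl-2,6-dimethyl-4-oxocyclohex-2-en-1-yl]methyl}prop-2-enoate | CCOC(=O)C(=C)C[C@]1(C=O)C(C)=CC(=O)C[C@H]1C | intermediate
9 | ethyl (3S,5R,10R)-6,10-dimethyl-1,8-dioxospiro[4.5]dec-6-ene-3-carboxylate | CCOC(=O)[C@@H]1CC(=O)[C@@]2(C1)C(C)=CC(=O)C[C@H]2C | intermediate
10 | ethyl (1R,3S,5R,10R)-1,8-dihydroxy-6,10-dimethylspiro[4.5]dec-6-ene-3-carboxylate (C8 epimers) | CCOC(=O)[C@@H]1C[C@@H](O)[C@@]2(C1)C(C)=CC(O)C[C@H]2C | intermediate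
11 | (1R,3S,5R,10R)-3-(2-hydroxypropan-2-yl)-6,10-dimethylspiro[4.5]dec-6-ene-1,8-diol (C8 epimers) | CC(C)(O)[C@@H]1C[C@@H](O)[C@@]2(C1)C(C)=CC(O)C[C@H]2C | intermediate
12 | (1R,3S,5R,10R)-1-hydroxy-3-(2-hydroxypropan-2-yl)-6,10-dimethylspiro[4.5]dec-6-en-8-one | CC(C)(O)[C@@H]1C[C@@H](O)[C@@]2(C1)C(C)=CC(=O)C[C@H]2C | intermediate
13 | (1R,3S,5R,10R)-3-(2-hydroxypropan-2-yl)-6,10-dimethyl-8-oxospiro[4.5]dec-6-en-1-yl 2-methylpropanoate | CC(C)(O)[C@@H]1C[C@@H](OC(=O)C(C)C)[C@@]2(C1)C(C)=CC(=O)C[C@H]2C | intermediate
14 | (1R,3S,5R,9R,10S)-9-(acetyloxy)-3-(2-hydroxypropan-2-yl)-6,10-dimethyl-8-oxospiro[4.5]dec-6-en-1-yl 2-methylpropanoate | CC(C)(O)[C@@H]1C[C@@H](OC(=O)C(C)C)[C@@]2(C1)C(C)=CC(=O)[C@H](OC(C)=O)[C@H]2C | intermediate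
15 | (1R,3S,5R,9R,10S)-9-(acetyloxy)-6,10-dimethyl-8-oxo-3-(prop-1-en-2-yl)spiro[4.5]dec-6-en-1-yl 2-methylpropanoate | C=C(C)[C@@H]1C[C@@H](OC(=O)C(C)C)[C@@]2(C1)C(C)=CC(=O)[C@H](OC(C)=O)[C@H]2C | target

**Step count**

Total steps: 10. Longest linear sequence: 10 steps (from 1; compounds 3 and 6 are bought).

**Steps most likely to fail**

Step 2. Protodesilylation of the acid-labile silyloxy diene may outrun conjugate addition, or the iminium catalyst may give poor enantiofacial control with this nucleophile. The fallback sets out from 2 and returns at 5, with an oxazolidinone auxiliary in place of the catalyst. Diene 2 is combined with (4R)-4-benzyl-3-[(2E)-but-2-enoyl]-1,3-oxazolidin-2-one (bought, or made in one step from the oxazolidinone and crotonyl chloride) and Et2AlCl in CH2Cl2 at −78 °C. This is a chelate-controlled Diels–Alder (or Mukaiyama–Michael/ring closure) on the face remote from the benzyl group. Acidic work-up removes the silyl group and methanol and should give the acyl oxazolidinone F1 with the methyl-bearing centre already R. LiBH4 in THF then cleaves the imide reductively and reduces the ketone, giving diol F2 and releasing the auxiliary. Dess–Martin periodinane oxidises both hydroxyl groups and returns 5.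

Step 4. After the Claisen shift, decarbonylation of the hindered aldehyde may deactivate the rhodium catalyst, or double stereodifferentiation may give poor facial control at C3. The fallback sets out from 8 (isolated by running only the thermal half of step 4) and returns at 10. Ring A is closed by metathesis and C3 is set by the C1 hydroxyl. An asymmetric Nozaki–Hiyama–Kishi vinylation (vinyl iodide, CrCl2, NiCl2 cat., chiral sulfonamide ligand, THF) adds to the aldehyde only, beside the enone and the acrylate, and should give allylic alcohol F3. Ring-closing metathesis between the vinyl group and the acrylate with the second-generation Grubbs catalyst (CH2Cl2, 40 °C) gives cyclopentenol F4. Hydrogenation with [Rh(nbd)(dppb)]BF4 (H2, CH2Cl2) delivers hydrogen to C2=C3 from the face of the C1 hydroxyl, so the ester ends trans to it in hydroxy keto ester F5. Luche reduction (NaBH4, CeCl3, MeOH) of the C8 ketone then gives 10.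

Step 10. Competing elimination toward the ring C3–H would give the isopropylidene isomer, which is hard to separate at the last stage. The fallback sets out from 10 and returns at 15, building the isopropenyl group regiospecifically from the ester carbon. Compound 10 with Me3SiCH2MgCl and CeCl3 in THF gives the bis(silylmethyl) carbinol F6. On silica gel F6 undergoes Peterson elimination to allylsilane F7. MnO2 restores the enone in F8, and 2-methylpropanoic anhydride/DMAP gives isobutyrate F9. Protodesilylation with CF3CO2H in CH2Cl2 at 0 °C (protonation at the terminal CH2, loss of silicon) gives the isopropenyl ester F10. α′-Acetoxylation with Mn(OAc)3 as in step 9 then gives 15.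

**Further compounds**

F1 | step 2 | (4R)-4-benzyl-3-{[(1S,6R)-2,6-dimethyl-4-oxocyclohex-2-en-1-yl]carbonyl}-1,3-oxazolidin-2-one | O=C1OC[C@@H](Cc2ccccc2)N1C(=O)[C@@H]1C(C)=CC(=O)C[C@H]1C
F2 | step 2 | (4S,5R)-4-(hydroxymethyl)-3,5-dimethylcyclohex-2-en-1-ol (C1 epimers) | OC[C@@H]1C(C)=CC(O)C[C@H]1C
F3 | step 4 | ethyl 2-({(1R,6R)-1-[(1R)-1-hydroxyprop-2-en-1-yl]-2,6-dimethyl-4-oxocyclohex-2-en-1-yl}methyl)prop-2-enoate | CCOC(=O)C(=C)C[C@]1([C@H](O)C=C)C(C)=CC(=O)C[C@H]1C
F4 | step 4 | ethyl (1R,5R,10R)-1-hydroxy-6,10-dimethyl-8-oxospiro[4.5]deca-2,6-diene-3-carboxylate | CCOC(=O)C1=C[C@@H](O)[C@@]2(C1)C(C)=CC(=O)C[C@H]2C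
F5 | step 4 | ethyl (1R,3S,5R,10R)-1-hydroxy-6,10-dimethyl-8-oxospiro[4.5]dec-6-ene-3-carboxylate | CCOC(=O)[C@@H]1C[C@@H](O)[C@@]2(C1)C(C)=CC(=O)C[C@H]2C
F6 | step 10 | (1R,3S,5R,10R)-3-[2-hydroxy-1,3-bis(trimethylsilyl)propan-2-yl]-6,10-dimethylspiro[4.5]dec-6-ene-1,8-diol (C8 epimers) | C[Si](C)(C)CC(O)(C[Si](C)(C)C)[C@@H]1C[C@@H](O)[C@@]2(C1)C(C)=CC(O)C[C@H]2C
F7 | step 10 | (1R,3S,5R,10R)-6,10-dimethyl-3-[3-(trimethylsilyl)prop-1-en-2-yl]spiro[4.5]dec-6-ene-1,8-diol (C8 epimers) | C=C(C[Si](C)(C)C)[C@@H]1C[C@@H](O)[C@@]2(C1)C(C)=CC(O)C[C@H]2C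
F8 | step 10 | (1R,3S,5R,10R)-1-hydroxy-6,10-dimethyl-3-[3-(trimethylsilyl)prop-1-en-2-yl]spiro[4.5]dec-6-en-8-one | C=C(C[Si](C)(C)C)[C@@H]1C[C@@H](O)[C@@]2(C1)C(C)=CC(=O)C[C@H]2C
F9 | step 10 | (1R,3S,5R,10R)-6,10-dimethyl-8-oxo-3-[3-(trimethylsilyl)prop-1-en-2-yl]spiro[4.5]dec-6-en-1-yl 2-methylpropanoate | C=C(C[Si](C)(C)C)[C@@H]1C[C@@H](OC(=O)C(C)C)[C@@]2(C1)C(C)=CC(=O)C[C@H]2C
F10 | step 10 | (1R,3S,5R,10R)-6,10-dimethyl-8-oxo-3-(prop-1-en-2-yl)spiro[4.5]dec-6-en-1-yl 2-methylpropanoate | C=C(C)[C@@H]1C[C@@H](OC(=O)C(C)C)[C@@]2(C1)C(C)=CC(=O)C[C@H]2C
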